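## Retrosynthetic overview

1. Target 29 ⇒ 28 by BCl3 de-ethylation at C2'–O; 28 ⇒ 26 + propanoyl chloride 27 by Friedel–Crafts propanoylation at the one free carbon (C1) of ring A; 26 ⇒ 25 by hydrogenolysis of three benzyl ethers.
2. Key disconnection of 25: ring B bonds C1'–C2' and C3'–C4', giving silyl ketene acetal diene 17 (carrying ring A and the bridge CH2) and 1-ethoxypent-1-yn-3-one 22. The strategy rests on ring B: its C6' methoxy, the only methyl ether, lies para to the C3' propanoyl carbon and between C5'–CH3 and the C1' bridge carbon, which is the place of the internal methoxy of a 1,3-dioxygenated diene; C2'–O and the C3' acyl group come from the ynone and C4'–OH from the ester carbon.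
3. 17 ⇐ enol ether 15 ⇐ β-keto ester 13 ⇐ acid 9 + methyl propanoate 10; 9 ⇐ aldehyde 4 + Meldrum's acid 5 (reductive Knoevenagel, so no ionisation-prone 2,4,6-trialkoxybenzyl halide is needed) ⇐ 2-methylphloroglucinol 1.
4. 22 ⇐ ethoxyethyne 18 + propanal 19 (addition, then oxidation).
5. Ring order: ring A is bought with 1; ring B is the only ring formed (step 9).

Key step: step 9

Assumption: the target has no stereocentre; enol ether 15 and diene 17 are carried as alkene mixtures because step 9 erases their geometry, and racemic centres in 13, 14, 21, 23 and 24 are destroyed later.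

## Route

Step 1
Reactants: 1 2-methylphloroglucinol
Product: 3 2,4,6-trihydroxy-3-methylbenzaldehyde, via aryl iminium chloride 2 (not isolated)
Conditions: POCl3 (1.1 equiv), DMF, EtOAc, 0 °C → rt; then H2O, 60 °C
Reagents that add atoms: N,N-dimethylformamide CN(C)C=O; water O
Why: Vilsmeier–Haack formylation; the two open ring carbons of 1 are equivalent and the first formyl group deactivates the ring, so one equivalent of reagent should give the mono-aldehyde.

Step 2
Reactants: 3 2,4,6-trihydroxy-3-methylbenzaldehyde
Product: 4 2,4,6-tris(benzyloxy)-3-methylbenzaldehyde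
Conditions: BnBr (3.6 equiv), K2CO3, DMF, 60 °C
Reagents that add atoms: benzyl bromide BrCc1ccccc1
Why: Williamson ether synthesis; the formyl group lowers the carbon nucleophilicity of the phenoxide so O-benzylation should win over C-benzylation, and excess halide with heating also alkylates the two hydrogen-bonded ortho hydroxyls.

Step 3
Reactants: 4 2,4,6-tris(benzyloxy)-3-methylbenzaldehyde; 5 Meldrum's acid (2,2-dimethyl-1,3-dioxane-4,6-dione)
Product: 9 3-[2,4,6-tris(benzyloxy)-3-methylphenyl]propanoic acid, via arylidene Meldrum's acid 6 (not isolated), via arylmethyl Meldrum's acid 7 (not isolated), via arylmethyl malonic acid 8 (not isolated)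
Conditions: HCO2H–Et3N (5:2), 95 °C
Reagents that add atoms: none
Why: One-pot reductive Knoevenagel sequence in triethylammonium formate (Knoevenagel condensation, conjugate hydride transfer from formate, hydrolysis and decarboxylation); benzyl ethers are inert to formate in the absence of palladium.

Step 4
Reactants: 9 3-[2,4,6-tris(benzyloxy)-3-methylphenyl]propanoic acid; 10 methyl propanoate
Product: 13 methyl 2-methyl-3-oxo-5-[2,4,6-tris(benzyloxy)-3-methylphenyl]pentanoate (racemic), via acyl imidazolide 11 (not isolated), via lithium enolate of methyl propanoate 12 (not isolated)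
Conditions: 9, CDI, THF, rt; add to 12 (3.3 equiv, from 10 and LiN(i-Pr)2, THF, −78 °C), −78 → 0 °C; cold dilute HCl
Reagents that add atoms: none
Why: Crossed Claisen-type C-acylation of an ester enolate by an acyl imidazolide; excess enolate absorbs the imidazole N–H and deprotonates the β-keto ester as it forms, which stops over-addition, and the racemic α-centre is removed in step 5.

Step 5
Reactants: 13 methyl 2-methyl-3-oxo-5-[2,4,6-tris(benzyloxy)-3-methylphenyl]pentanoate
Product: 15 methyl 3-methoxy-2-methyl-5-[2,4,6-tris(benzyloxy)-3-methylphenyl]pent-2-enoate (E/Z mixture), via dimethyl ketal 14 (not isolated)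
Conditions: HC(OMe)3, cat. H2SO4, MeOH, rt; then cat. TsOH, PhMe, 80 °C (loss of MeOH)
Reagents that add atoms: trimethyl orthoformate COC(OC)OC; methanol CO
Why: Acid-catalysed ketalisation with an orthoester followed by elimination of methanol to the conjugated enol ether, a path that cannot C-methylate; any pent-3-enoate isomer is harmless because it gives the same dienolate in step 6.

Step 6
Reactants: 15 methyl 3-methoxy-2-methyl-5-[2,4,6-tris(benzyloxy)-3-methylphenyl]pent-2-enoate
Product: 17 trimethyl{[1,3-dimethoxy-2-methyl-5-[2,4,6-tris(benzyloxy)-3-methylphenyl]penta-1,3-dien-1-yl]oxy}silane (alkene mixture; used crude), via lithium dienolate 16 (not isolated)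
Conditions: LiN(i-Pr)2, THF, −78 °C; then Me3SiCl, −78 °C → rt; filter, concentrate
Reagents that add atoms: chlorotrimethylsilane C[Si](C)(C)Cl
Why: γ-Deprotonation of a β-alkoxy enoate and O-silylation of the dienolate, the standard preparation of Brassard-type dienes; ring A carries no ketone, so the base meets no competing acidic site.

Step 7
Reactants: 18 ethoxyethyne; 19 propanal
Product: 21 1-ethoxypent-1-yn-3-ol (racemic), via lithium ethoxyacetylide 20 (not isolated)
Conditions: n-BuLi, THF, −78 °C; then 19, −78 °C; H2O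
Reagents that add atoms: none
Why: 1,2-Addition of a lithium acetylide to an aldehyde; the neutral quench avoids acid-induced Meyer–Schuster rearrangement of the ynol ether carbinol, and the racemic carbinol centre is removed in step 8.

Step 8
Reactants: 21 1-ethoxypent-1-yn-3-ol
Product: 22 1-ethoxypent-1-yn-3-one
Conditions: activated MnO2 (excess), CH2Cl2, rt; filter, concentrate cold, use at once
Reagents that add atoms: none
Why: MnO2 oxidation of a propargylic alcohol under neutral, anhydrous conditions, which should spare the acid- and water-sensitive push–pull ynone.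

Step 9
Reactants: 17 trimethyl{[1,3-dimethoxy-2-methyl-5-[2,4,6-tris(benzyloxy)-3-methylphenyl]penta-1,3-dien-1-yl]oxy}silane; 22 1-ethoxypent-1-yn-3-one
Product: 25 1-[2-ethoxy-6-hydroxy-4-methoxy-5-methyl-3-{[2,4,6-tris(benzyloxy)-3-methylphenyl]methyl}phenyl]propan-1-one, via cyclohexadiene cycloadduct 23 (not isolated), via cyclohexadienone 24 (not isolated)
Conditions: PhMe, 0 °C → 60 °C; then cat. TsOH, CH2Cl2, rt
Reagents that add atoms: none
Why: Proposed new method: the reaction should run as a polar, stepwise (4+2) in which the diene terminus C4 of 17 (future C1') adds in vinylogous Mukaiyama–Michael fashion to the ethoxy-bearing carbon of push–pull ynone 22 (future C2'), and the resulting allenolate carbon (future C3') then closes on the O-silylated dialkoxycarbenium carbon (future C4') in a 6-(enolexo)-exo-trig ring closure to give 23. Loss of MeOSiMe3 from the mixed acetal carbon gives dienone 24, whose C1' hydrogen enolises to the phenol, so ring B is made and aromatised in one operation. The closest known reaction type is the Diels–Alder/aromatisation of Brassard-type 1-alkoxy-1-silyloxy-3-alkoxybutadienes with acetylenic ketones, acetylenic esters and quinones; new here are the β-alkoxy ynone as the two-carbon partner and the bulky C4 substituent on the diene. The selectivity needed is regiochemical and both partners enforce it: the ketene acetal makes C4 the nucleophilic end and the carbonyl makes the ethoxy carbon the electrophilic end, so the propanoyl carbon ends between two oxygens and the diene methoxy ends para to it as C6'–OMe, while attack through C2 is disfavoured because it would build a quaternary centre. No stereocentre survives aromatisation, and because bond formation is stepwise the mixed alkene geometry of 17 should not matter.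

Step 10
Reactants: 25 1-[2-ethoxy-6-hydroxy-4-methoxy-5-methyl-3-{[2,4,6-tris(benzyloxy)-3-methylphenyl]methyl}phenyl]propan-1-one
Product: 26 1-[2-ethoxy-6-hydroxy-4-methoxy-5-methyl-3-[(2,4,6-trihydroxy-3-methylphenyl)methyl]phenyl]propan-1-one
Conditions: H2 (1 atm), Pd/C (palladium metal on carbon), EtOAc–MeOH, rt
Reagents that add atoms: none
Why: Catalytic hydrogenolysis of aryl benzyl ethers; the diarylmethane C–C bonds and the hindered, hydrogen-bonded aryl ketone should not be reduced at one atmosphere and room temperature.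

Step 11
Reactants: 26 1-[2-ethoxy-6-hydroxy-4-methoxy-5-methyl-3-[(2,4,6-trihydroxy-3-methylphenyl)methyl]phenyl]propan-1-one; 27 propanoyl chloride
Product: 28 1-[3-[(2-ethoxy-4-hydroxy-6-methoxy-5-methyl-3-propanoylphenyl)methyl]-2,4,6-trihydroxy-5-methylphenyl]propan-1-one
Conditions: EtCOCl (1.2 equiv), AlCl3, CH2Cl2–PhNO2, 0 °C → rt; then cold aq. HCl
Reagents that add atoms: none
Why: Friedel–Crafts acylation of a phloroglucinol nucleus; ring A has a single unsubstituted carbon and ring B has none, so only one C-acylation product is possible, and any material that loses the C2' ethyl group under AlCl3 is already the target and is carried through step 12.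

Step 12
Reactants: 28 1-[3-[(2-ethoxy-4-hydroxy-6-methoxy-5-methyl-3-propanoylphenyl)methyl]-2,4,6-trihydroxy-5-methylphenyl]propan-1-one
Product: 29 1-[3-[(2,4-dihydroxy-6-methoxy-5-methyl-3-propanoylphenyl)methyl]-2,4,6-trihydroxy-5-methylphenyl]propan-1-one (target, CNP0215809.0)
Conditions: BCl3 (excess), CH2Cl2, −78 → 0 °C; then H2O
Reagents that add atoms: none
Why: Chelation-directed BCl3 dealkylation of an aryl alkyl ether ortho to a ketone; the C6' methyl ether is para to the ketone, cannot chelate, and should survive at low temperature.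

## Compound list

1 | 2-methylphloroglucinol (2-methylbenzene-1,3,5-triol) | Cc1c(O)cc(O)cc1O | starting material
2 | N-[(2,4,6-trihydroxy-3-methylphenyl)methylidene]-N-methylmethanaminium chloride | C[N+](C)=Cc1c(O)cc(O)c(C)c1O.[Cl-] | intermediate
3 | 2,4,6-trihydroxy-3-methylbenzaldehyde | O=Cc1c(O)cc(O)c(C)c1O | intermediate
4 | 2,4,6-tris(benzyloxy)-3-methylbenzaldehyde | O=Cc1c(OCc2ccccc2)cc(OCc2ccccc2)c(C)c1OCc1ccccc1 | intermediate
5 | Meldrum's acid (2,2-dimethyl-1,3-dioxane-4,6-dione) | CC1(C)OC(=O)CC(=O)O1 | starting material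
6 | 2,2-dimethyl-5-{[2,4,6-tris(benzyloxy)-3-methylphenyl]methylidene}-1,3-dioxane-4,6-dione | CC1(C)OC(=O)C(=Cc2c(OCc3ccccc3)cc(OCc3ccccc3)c(C)c2OCc2ccccc2)C(=O)O1 | intermediate
7 | 2,2-dimethyl-5-{[2,4,6-tris(benzyloxy)-3-methylphenyl]methyl}-1,3-dioxane-4,6-dione | CC1(C)OC(=O)C(Cc2c(OCc3ccccc3)cc(OCc3ccccc3)c(C)c2OCc2ccccc2)C(=O)O1 | intermediate
8 | 2-{[2,4,6-tris(benzyloxy)-3-methylphenyl]methyl}propanedioic acid | OC(=O)C(Cc1c(OCc2ccccc2)cc(OCc2ccccc2)c(C)c1OCc1ccccc1)C(=O)O | intermediate
9 | 3-[2,4,6-tris(benzyloxy)-3-methylphenyl]propanoic acid | OC(=O)CCc1c(OCc2ccccc2)cc(OCc2ccccc2)c(C)c1OCc1ccccc1 | intermediate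
10 | methyl propanoate | CCC(=O)OC | starting material
11 | 1-(imidazol-1-yl)-3-[2,4,6-tris(benzyloxy)-3-methylphenyl]propan-1-one | O=C(CCc1c(OCc2ccccc2)cc(OCc2ccccc2)c(C)c1OCc1ccccc1)n1ccnc1 | intermediate
12 | lithium enolate of methyl propanoate (lithium 1-methoxyprop-1-en-1-olate) | [Li+].CC=C([O-])OC | intermediate
13 | methyl 2-methyl-3-oxo-5-[2,4,6-tris(benzyloxy)-3-methylphenyl]pentanoate (racemic) | COC(=O)C(C)C(=O)CCc1c(OCc2ccccc2)cc(OCc2ccccc2)c(C)c1OCc1ccccc1 | intermediate
14 | methyl 3,3-dimethoxy-2-methyl-5-[2,4,6-tris(benzyloxy)-3-methylphenyl]pentanoate (racemic) | COC(=O)C(C)C(OC)(OC)CCc1c(OCc2ccccc2)cc(OCc2ccccc2)c(C)c1OCc1ccccc1 | intermediate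
15 | methyl 3-methoxy-2-methyl-5-[2,4,6-tris(benzyloxy)-3-methylphenyl]pent-2-enoate (E/Z mixture) | COC(=O)C(C)=C(OC)CCc1c(OCc2ccccc2)cc(OCc2ccccc2)c(C)c1OCc1ccccc1 | intermediate
16 | lithium dienolate of 15 (lithium 1,3-dimethoxy-2-methyl-5-[2,4,6-tris(benzyloxy)-3-methylphenyl]penta-1,3-dien-1-olate) | [Li+].COC([O-])=C(C)C(OC)=CCc1c(OCc2ccccc2)cc(OCc2ccccc2)c(C)c1OCc1ccccc1 | intermediate
17 | trimethyl{[1,3-dimethoxy-2-methyl-5-[2,4,6-tris(benzyloxy)-3-methylphenyl]penta-1,3-dien-1-yl]oxy}silane (alkene mixture) | COC(O[Si](C)(C)C)=C(C)C(OC)=CCc1c(OCc2ccccc2)cc(OCc2ccccc2)c(C)c1OCc1ccccc1 | intermediate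
18 | ethoxyethyne | C#COCC | starting material
19 | propanal | CCC=O | starting material
20 | lithium ethoxyacetylide | [Li+].[C-]#COCC | intermediate
21 | 1-ethoxypent-1-yn-3-ol (racemic) | CCOC#CC(O)CC | intermediate
22 | 1-ethoxypent-1-yn-3-one | CCOC#CC(=O)CC | intermediate
23 | 1-[2-ethoxy-4,6-dimethoxy-5-methyl-3-{[2,4,6-tris(benzyloxy)-3-methylphenyl]methyl}-6-(trimethylsilyloxy)cyclohexa-1,4-dien-1-yl]propan-1-one (diastereomer mixture, racemic) | CCOC1=C(C(=O)CC)C(OC)(O[Si](C)(C)C)C(C)=C(OC)C1Cc2c(OCc3ccccc3)cc(OCc3ccccc3)c(C)c2OCc2ccccc2 | intermediate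
24 | 3-ethoxy-5-methoxy-6-methyl-2-propanoyl-4-{[2,4,6-tris(benzyloxy)-3-methylphenyl]methyl}cyclohexa-2,5-dien-1-one (racemic) | CCOC1=C(C(=O)CC)C(=O)C(C)=C(OC)C1Cc2c(OCc3ccccc3)cc(OCc3ccccc3)c(C)c2OCc2ccccc2 | intermediate
25 | 1-[2-ethoxy-6-hydroxy-4-methoxy-5-methyl-3-{[2,4,6-tris(benzyloxy)-3-methylphenyl]methyl}phenyl]propan-1-one | CCOc1c(Cc2c(OCc3ccccc3)cc(OCc3ccccc3)c(C)c2OCc2ccccc2)c(OC)c(C)c(O)c1C(=O)CC | intermediate
26 | 1-[2-ethoxy-6-hydroxy-4-methoxy-5-methyl-3-[(2,4,6-trihydroxy-3-methylphenyl)methyl]phenyl]propan-1-one | CCOc1c(Cc2c(O)cc(O)c(C)c2O)c(OC)c(C)c(O)c1C(=O)CC | intermediate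
27 | propanoyl chloride | CCC(Cl)=O | starting material
28 | 1-[3-[(2-ethoxy-4-hydroxy-6-methoxy-5-methyl-3-propanoylphenyl)methyl]-2,4,6-trihydroxy-5-methylphenyl]propan-1-one | CCOc1c(Cc2c(O)c(C(=O)CC)c(O)c(C)c2O)c(OC)c(C)c(O)c1C(=O)CC | intermediate
29 | 1-[3-[(2,4-dihydroxy-6-methoxy-5-methyl-3-propanoylphenyl)methyl]-2,4,6-trihydroxy-5-methylphenyl]propan-1-one | CCC(=O)c1c(O)c(C)c(O)c(Cc2c(O)c(C(=O)CC)c(O)c(C)c2OC)c1O | target

## Step count and risks

Total step count: 12. Longest linear sequence: 10 steps (steps 1–6 and 9–12, from 2-methylphloroglucinol); steps 7–8 form a two-step side branch.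

Steps most likely to fail:

Step 9 (proposed new method). The first C–C bond may form slowly or not at all, because the ethoxy donor lowers the electrophilicity of the ynone and the diene terminus is hindered by the arylmethyl group. The reaction may also divert to (2+2) addition across the ketene acetal, stop at an open-chain Michael adduct, lose the diene by hydrolysis, or aromatise with loss of silanol instead of methanol. The fallback uses the known late-stage methylene bridging of two acylphloroglucinols; it sets out from 1 and 27 and returns at 29. Friedel–Crafts propanoylation of 1 with 27 (AlCl3, CH2Cl2–PhNO2) should give 1-(2,4,6-trihydroxy-3-methylphenyl)propan-1-one F1. One portion of F1 is methylated at the only hydroxyl not hydrogen-bonded to the ketone (Me2SO4, one equivalent, K2CO3, acetone) to give 1-(2,6-dihydroxy-4-methoxy-3-methylphenyl)propan-1-one F2. A Mannich reaction at its single open ring carbon (aqueous CH2O, Me2NH, EtOH) gives 1-{3-[(dimethylamino)methyl]-2,6-dihydroxy-4-methoxy-5-methylphenyl}propan-1-one F3. Heating F3 with F1 in dioxane should release the ortho-quinone methide of ring B, which is captured at the open carbon of F1 to give 29 directly.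

Step 11. Under AlCl3 the methylene bridge between two very electron-rich rings may cleave and recombine (ipso-protonation and retro-Friedel–Crafts scrambling), the phenols may be O-acylated without Fries migration, and the ring B ethers may be cleaved unselectively. The fallback moves the acylation to the benzyl ether stage and avoids a metal Lewis acid; it sets out from 25 and returns at 28. Compound 25 is treated with the mixed anhydride from propanoic acid and trifluoroacetic anhydride (CH2Cl2, 0 °C → rt, then brief K2CO3/MeOH to cleave any aryl ester), which should acylate the free carbon of the trialkoxy ring A. This gives 1-[2,4,6-tris(benzyloxy)-3-[(2-ethoxy-4-hydroxy-6-methoxy-5-methyl-3-propanoylphenyl)methyl]-5-methylphenyl]propan-1-one F4, and hydrogenolysis (H2, Pd/C, EtOAc–MeOH) then gives 28.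

Step 5. Enol ether formation may stall at the ketal or proceed slowly, because the α-methyl β-keto ester is hindered and little enolised, and prolonged acid treatment may return ketone on work-up. The fallback installs the methoxy group by conjugate addition instead of carbonyl derivatisation; it sets out from 9 and returns at 15. Acid 9 is converted with oxalyl chloride (cat. DMF, CH2Cl2) into 3-[2,4,6-tris(benzyloxy)-3-methylphenyl]propanoyl chloride F5. Treatment with Et3N and methyl 2-(triphenylphosphoranylidene)propanoate (ketene formation and Wittig olefination) gives methyl 2-methyl-5-[2,4,6-tris(benzyloxy)-3-methylphenyl]penta-2,3-dienoate F6. Addition of NaOMe in MeOH to the central allene carbon and equilibration should give 15.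

Further compounds
F1 | step 9 | 1-(2,4,6-trihydroxy-3-methylphenyl)propan-1-one | CCC(=O)c1c(O)cc(O)c(C)c1O
F2 | step 9 | 1-(2,6-dihydroxy-4-methoxy-3-methylphenyl)propan-1-one | CCC(=O)c1c(O)cc(OC)c(C)c1O
F3 | step 9 | 1-{3-[(dimethylamino)methyl]-2,6-dihydroxy-4-methoxy-5-methylphenyl}propan-1-one | CCC(=O)c1c(O)c(CN(C)C)c(OC)c(C)c1O
F4 | step 11 | 1-[2,4,6-tris(benzyloxy)-3-[(2-ethoxy-4-hydroxy-6-methoxy-5-methyl-3-propanoylphenyl)methyl]-5-methylphenyl]propan-1-one | CCOc1c(Cc2c(OCc3ccccc3)c(C(=O)CC)c(OCc3ccccc3)c(C)c2OCc2ccccc2)c(OC)c(C)c(O)c1C(=O)CC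
F5 | step 5 | 3-[2,4,6-tris(benzyloxy)-3-methylphenyl]propanoyl chloride | ClC(=O)CCc1c(OCc2ccccc2)cc(OCc2ccccc2)c(C)c1OCc1ccccc1
F6 | step 5 | methyl 2-methyl-5-[2,4,6-tris(benzyloxy)-3-methylphenyl]penta-2,3-dienoate (racemic allene) | COC(=O)C(C)=C=CCc1c(OCc2ccccc2)cc(OCc2ccccc2)c(C)c1OCc1ccccc1
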